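**Retrosynthetic overview**

1. Target 22 ⇐ decabenzyl ether 21 ⇐ bromophenol 18, by Heck coupling with styrene 9 and excision of one phenolic oxygen through its triflate. The dihydrofuran rings are called A (carries the 3,5-dihydroxyphenyl group), B (middle) and C (its benzo ring carries the dihydroxystyryl group); each unit uses 2,3-dihydro-1-benzofuran locants.
2. Ring C (O1, C2, C3, C3a, C7a) ⇐ trimer stilbene 17 + bromoquinone 5, by a Lewis-acid-promoted (3+2) annulation that makes C3–C3a and C2–O1 in one operation and sets C2 and C3.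
3. Feature used: C2 of ring C carries a 4-oxygenated phenyl ring, so the alkene carbon that becomes C3 is nucleophilic and C2 is a stabilised benzylic cation. On the benzo ring, O1 (at C7a) and the C6 oxygen are meta, with C3a para to the C6 oxygen; with one more oxygen at C5 this is a 2-alkoxy-1,4-benzoquinone attacked at its C5. That extra oxygen is removed afterwards.
4. 17 ⇐ the same cycle run twice before (annulation, triflation, Heck with 7, formate reduction): ring A from resveratrol tribenzyl ether 2 under the chiral Lewis acid made from TiCl4, Ti(OiPr)4 and TADDOL, ring B from 13 under control by ring A.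
5. Order of ring formation: ring A (step 6) → ring B (step 10) → ring C (step 14). All benzene rings are bought or come from quinone 5.

Key step: step 14

Assumption: the complex of TiCl2(OiPr)2 with TADDOL, trans-2,2-dimethyl-α,α,α',α'-tetraphenyl-1,3-dioxolane-4,5-dimethanol, is taken to be enantioselective in step 6; the ligand enantiomer that furnishes the (2R,3R) series is the one used.

**Route**

Step 1
Reactants: 1 (E)-resveratrol
Product: 2 (E)-3,4',5-tris(benzyloxy)stilbene
Conditions: BnBr, K2CO3, DMF, 60 °C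
Reagents that add atoms: benzyl bromide, BrCc1ccccc1
Why: Williamson etherification of the three phenols gives the alkene partner with a para-alkoxy donor on one ring.

Step 2
Reactants: 3 2-(benzyloxy)phenol
Product: 4 2-(benzyloxy)-6-bromophenol
Conditions: NBS, i-Pr2NH (10 mol %), CH2Cl2, 0 °C
Reagents that add atoms: N-bromosuccinimide, O=C1CCC(=O)N1Br
Why: Amine-catalysed electrophilic bromination of a phenol is ortho-selective and should put bromine on the one free position next to the hydroxyl group.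

Step 3
Reactants: 4 2-(benzyloxy)-6-bromophenol
Product: 5 2-(benzyloxy)-6-bromo-1,4-benzoquinone
Conditions: (KSO3)2NO (Fremy's salt), KH2PO4, acetone/H2O, rt
Reagents that add atoms: potassium nitrosodisulfonate, [K+].[K+].[O]N(S(=O)(=O)[O-])S(=O)(=O)[O-]
Why: Teuber oxidation of a 2,6-disubstituted phenol with a free para position should give the para-quinone.

Step 4
Reactants: 6 4-(benzyloxy)benzaldehyde
Product: 7 4-(benzyloxy)styrene
Conditions: Ph3PCH3Br, KOtBu, THF, 0 °C → rt
Reagents that add atoms: methyltriphenylphosphonium bromide, C[P+](c1ccccc1)(c1ccccc1)c1ccccc1.[Br-]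
Why: Wittig methylenation of an aromatic aldehyde.

Step 5
Reactants: 8 3,4-bis(benzyloxy)benzaldehyde
Product: 9 3,4-bis(benzyloxy)styrene
Conditions: Ph3PCH3Br, KOtBu, THF, 0 °C → rt
Reagents that add atoms: methyltriphenylphosphonium bromide, C[P+](c1ccccc1)(c1ccccc1)c1ccccc1.[Br-]
Why: Wittig methylenation of an aromatic aldehyde.

Step 6
Reactants: 2 (E)-3,4',5-tris(benzyloxy)stilbene; 5 2-(benzyloxy)-6-bromo-1,4-benzoquinone
Product: 10 ring A bromophenol, (2R,3R)
Conditions: TiCl4, Ti(OiPr)4, TADDOL (1:1:2, 2.5 equiv of titanium, ligand enantiomer chosen for the 2R,3R product), CH2Cl2, −78 → −40 °C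
Reagents that add atoms: none
Why: Lewis-acid-promoted (3+2) annulation of a 2-alkoxy-1,4-benzoquinone with an (E)-1-aryl alkene: the alkene carbon remote from the 4-benzyloxyphenyl ring adds to C5 of the chelated quinone, the benzylic cation is closed by the neighbouring carbonyl oxygen to the trans ring, and the TADDOL ligand on titanium should select the alkene face so that both centres come out (2R,3R), with enantiomeric purity to be raised by crystallisation of 10 or 11.

Step 7
Reactants: 10 ring A bromophenol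
Product: 11 ring A bromo triflate
Conditions: Tf2O, pyridine, CH2Cl2, 0 °C
Reagents that add atoms: trifluoromethanesulfonic anhydride, O=S(=O)(OS(=O)(=O)C(F)(F)F)C(F)(F)F
Why: O-sulfonylation turns the hydroxyl group that came from the quinone into a leaving group for its later reductive removal.

Step 8
Reactants: 11 ring A bromo triflate; 7 4-(benzyloxy)styrene
Product: 12 ring A stilbene triflate
Conditions: Pd2(dba)3 (2.5 mol %), [HP(t-Bu)3]BF4 (10 mol %), Cy2NMe, 1,4-dioxane, 80 °C
Reagents that add atoms: none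
Why: Mizoroki–Heck reaction; the bulky electron-rich phosphine should insert palladium into C–Br in preference to C–OTf, and syn insertion followed by syn β-hydride elimination gives the (E)-alkene.

Step 9
Reactants: 12 ring A stilbene triflate
Product: 13 dimer stilbene (pentabenzyl ether)
Conditions: Pd(OAc)2 (5 mol %), dppp, HCO2H, Et3N, DMF, 70 °C
Reagents that add atoms: none
Why: Palladium-catalysed reduction of an aryl triflate by formate replaces C–OTf by C–H, and this homogeneous system should leave benzyl ethers and the stilbene alone.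

Step 10
Reactants: 13 dimer stilbene; 5 2-(benzyloxy)-6-bromo-1,4-benzoquinone
Product: 14 ring B bromophenol, (2S,3S) in ring B
Conditions: 5, TiCl4/Ti(OiPr)4 (1:1, 2.5 equiv), CH2Cl2, −78 °C; then 13, −78 → −30 °C
Reagents that add atoms: none
Why: Same (3+2) annulation; with the styryl chain turned away from C3 of ring A, the 3,5-bis(benzyloxy)phenyl group on that carbon lies over one face of the C4 alkene, so the quinone should add to the open face and give (3S), and trans closure then gives (2S).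

Step 11
Reactants: 14 ring B bromophenol
Product: 15 ring B bromo triflate
Conditions: Tf2O, pyridine, CH2Cl2, 0 °C
Reagents that add atoms: trifluoromethanesulfonic anhydride, O=S(=O)(OS(=O)(=O)C(F)(F)F)C(F)(F)F
Why: O-sulfonylation of the quinone-derived hydroxyl group, as in step 7.

Step 12
Reactants: 15 ring B bromo triflate; 7 4-(benzyloxy)styrene
Product: 16 ring B stilbene triflate
Conditions: Pd2(dba)3 (2.5 mol %), [HP(t-Bu)3]BF4 (10 mol %), Cy2NMe, 1,4-dioxane, 80 °C
Reagents that add atoms: none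
Why: Bromide-selective Mizoroki–Heck reaction giving the (E)-stilbene, as in step 8.

Step 13
Reactants: 16 ring B stilbene triflate
Product: 17 trimer stilbene (heptabenzyl ether)
Conditions: Pd(OAc)2 (5 mol %), dppp, HCO2H, Et3N, DMF, 70 °C
Reagents that add atoms: none
Why: Palladium-catalysed formate reduction of the aryl triflate, as in step 9.

Step 14
Reactants: 17 trimer stilbene; 5 2-(benzyloxy)-6-bromo-1,4-benzoquinone
Product: 18 ring C bromophenol, (2R,3R) in ring C
Conditions: 5, TiCl4/Ti(OiPr)4 (1:1, 2.5 equiv), CH2Cl2, −78 °C; then 17, −78 → −30 °C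
Reagents that add atoms: none
Why: The quinone, bound to tetravalent titanium through C1=O and the benzyloxy oxygen, is attacked at its C5 (the CH next to C–Br) by the alkene carbon of 17 that is remote from the 4-benzyloxyphenyl ring, and the resulting 4-benzyloxybenzyl cation is captured by the neighbouring quinone oxygen before tautomerisation to the phenol. The closest known reaction type is the Lewis-acid-promoted (3+2) annulation of 2-alkoxy-1,4-benzoquinones with (E)-1-arylpropenes to trans-2-aryl-2,3-dihydrobenzofuran-5-ols. Ring C is closed by 5-exo-trig attack of oxygen on the cationic benzylic carbon, counted on its para-quinone-methide oxocarbenium form (the C2–O1 bond), after the C3–C3a bond has formed. C3 is controlled by ring B: with the styryl chain turned away from C3 of ring B, the aryl group on that carbon (the ring A unit) covers one face of the alkene, so the quinone should add anti to it and give (3R); C2 is controlled by C3, the two aryl groups ending trans (2R) in the closure. The step needs attack at quinone C5 and not C3 or C6 (secured by chelation and by the bromine on C6), the alkene and not a benzo-ring carbon as the nucleophile, and C–C bonding at the alkene carbon next to ring B (both secured by the para-benzyloxy group, which activates that carbon and stabilises the cation on the other).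

Step 15
Reactants: 18 ring C bromophenol
Product: 19 ring C bromo triflate
Conditions: Tf2O, pyridine, CH2Cl2, 0 °C
Reagents that add atoms: trifluoromethanesulfonic anhydride, O=S(=O)(OS(=O)(=O)C(F)(F)F)C(F)(F)F
Why: O-sulfonylation of the quinone-derived hydroxyl group, as in step 7.

Step 16
Reactants: 19 ring C bromo triflate; 9 3,4-bis(benzyloxy)styrene
Product: 20 tetramer stilbene triflate
Conditions: Pd2(dba)3 (2.5 mol %), [HP(t-Bu)3]BF4 (10 mol %), Cy2NMe, 1,4-dioxane, 80 °C
Reagents that add atoms: none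
Why: Bromide-selective Mizoroki–Heck reaction installs the (E)-3,4-dioxygenated styryl group on C4 of ring C.

Step 17
Reactants: 20 tetramer stilbene triflate
Product: 21 decabenzyl ether of the target
Conditions: Pd(OAc)2 (5 mol %), dppp, HCO2H, Et3N, DMF, 70 °C
Reagents that add atoms: none
Why: Palladium-catalysed formate reduction removes the last quinone-derived oxygen as in step 9.

Step 18
Reactants: 21 decabenzyl ether
Product: 22 target (CNP0099535.1)
Conditions: BCl3, C6HMe5, CH2Cl2, −78 °C; then MeOH, aqueous work-up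
Reagents that add atoms: none
Why: Lewis-acid debenzylation with pentamethylbenzene as benzyl-cation scavenger is non-reductive, so the stilbene should survive, and any reversible ionisation of a benzylic C2–O1 bond should reclose to the trans ring.

**Compound list**

1 | (E)-resveratrol, (E)-3,4',5-trihydroxystilbene | Oc1ccc(/C=C/c2cc(O)cc(O)c2)cc1 | starting material
2 | (E)-3,4',5-tris(benzyloxy)stilbene | O(Cc9ccccc9)c1ccc(/C=C/c2cc(OCc9ccccc9)cc(OCc9ccccc9)c2)cc1 | intermediate
3 | 2-(benzyloxy)phenol | Oc1ccccc1OCc9ccccc9 | starting material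
4 | 2-(benzyloxy)-6-bromophenol | Oc1c(Br)cccc1OCc9ccccc9 | intermediate
5 | 2-(benzyloxy)-6-bromo-1,4-benzoquinone | O=C1C=C(OCc9ccccc9)C(=O)C(Br)=C1 | intermediate
6 | 4-(benzyloxy)benzaldehyde | O=Cc1ccc(OCc9ccccc9)cc1 | starting material
7 | 4-(benzyloxy)styrene | C=Cc1ccc(OCc9ccccc9)cc1 | intermediate
8 | 3,4-bis(benzyloxy)benzaldehyde | O=Cc1ccc(OCc9ccccc9)c(OCc9ccccc9)c1 | starting material
9 | 3,4-bis(benzyloxy)styrene | C=Cc1ccc(OCc9ccccc9)c(OCc9ccccc9)c1 | intermediate
10 | ring A bromophenol: (2R,3R)-6-(benzyloxy)-2-[4-(benzyloxy)phenyl]-3-[3,5-bis(benzyloxy)phenyl]-4-bromo-2,3-dihydro-1-benzofuran-5-ol | Brc1c(O)c(OCc9ccccc9)cc2c1[C@@H](c1cc(OCc9ccccc9)cc(OCc9ccccc9)c1)[C@H](c1ccc(OCc9ccccc9)cc1)O2 | intermediate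
11 | ring A bromo triflate: 10 with the C5 hydroxyl as its trifluoromethanesulfonate, (2R,3R) | Brc1c(OS(=O)(=O)C(F)(F)F)c(OCc9ccccc9)cc2c1[C@@H](c1cc(OCc9ccccc9)cc(OCc9ccccc9)c1)[C@H](c1ccc(OCc9ccccc9)cc1)O2 | intermediate
12 | ring A stilbene triflate: 11 with Br at C4 replaced by (E)-2-[4-(benzyloxy)phenyl]ethenyl, (2R,3R) | O(Cc9ccccc9)c3ccc(/C=C/c1c(OS(=O)(=O)C(F)(F)F)c(OCc9ccccc9)cc2c1[C@@H](c1cc(OCc9ccccc9)cc(OCc9ccccc9)c1)[C@H](c1ccc(OCc9ccccc9)cc1)O2)cc3 | intermediate
13 | dimer stilbene: (2R,3R)-6-(benzyloxy)-2-[4-(benzyloxy)phenyl]-3-[3,5-bis(benzyloxy)phenyl]-4-{(E)-2-[4-(benzyloxy)phenyl]ethenyl}-2,3-dihydro-1-benzofuran | O(Cc9ccccc9)c3ccc(/C=C/c1cc(OCc9ccccc9)cc2c1[C@@H](c1cc(OCc9ccccc9)cc(OCc9ccccc9)c1)[C@H](c1ccc(OCc9ccccc9)cc1)O2)cc3 | intermediate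
14 | ring B bromophenol: (2S,3S)-6-(benzyloxy)-2-[4-(benzyloxy)phenyl]-4-bromo-2,3-dihydro-1-benzofuran-5-ol carrying at C3 the C4 of the ring A unit (2R,3R)-6-(benzyloxy)-2-[4-(benzyloxy)phenyl]-3-[3,5-bis(benzyloxy)phenyl]-2,3-dihydro-1-benzofuran | O(Cc9ccccc9)c1ccc([C@H]2Oc3cc(OCc9ccccc9)c(O)c(Br)c3[C@@H]2c2cc(OCc9ccccc9)cc3c2[C@@H](c2cc(OCc9ccccc9)cc(OCc9ccccc9)c2)[C@H](c2ccc(OCc9ccccc9)cc2)O3)cc1 | intermediate
15 | ring B bromo triflate: 14 with the ring B C5 hydroxyl as its trifluoromethanesulfonate; ring A (2R,3R), ring B (2S,3S) | O(Cc9ccccc9)c1ccc([C@H]2Oc3cc(OCc9ccccc9)c(OS(=O)(=O)C(F)(F)F)c(Br)c3[C@@H]2c2cc(OCc9ccccc9)cc3c2[C@@H](c2cc(OCc9ccccc9)cc(OCc9ccccc9)c2)[C@H](c2ccc(OCc9ccccc9)cc2)O3)cc1 | intermediate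
16 | ring B stilbene triflate: 15 with Br at C4 of ring B replaced by (E)-2-[4-(benzyloxy)phenyl]ethenyl | O(Cc9ccccc9)c1ccc([C@H]2Oc3cc(OCc9ccccc9)c(OS(=O)(=O)C(F)(F)F)c(/C=C/c4ccc(OCc9ccccc9)cc4)c3[C@@H]2c2cc(OCc9ccccc9)cc3c2[C@@H](c2cc(OCc9ccccc9)cc(OCc9ccccc9)c2)[C@H](c2ccc(OCc9ccccc9)cc2)O3)cc1 | intermediate
17 | trimer stilbene (heptabenzyl ether): 16 with OTf replaced by H; ring A (2R,3R), ring B (2S,3S), (E)-alkene on C4 of ring B | O(Cc9ccccc9)c1ccc([C@H]2Oc3cc(OCc9ccccc9)cc(/C=C/c4ccc(OCc9ccccc9)cc4)c3[C@@H]2c2cc(OCc9ccccc9)cc3c2[C@@H](c2cc(OCc9ccccc9)cc(OCc9ccccc9)c2)[C@H](c2ccc(OCc9ccccc9)cc2)O3)cc1 | intermediate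
18 | ring C bromophenol: the ring A–ring B unit of 17 carrying at C4 of ring B the C3 of a (2R,3R)-6-(benzyloxy)-2-[4-(benzyloxy)phenyl]-4-bromo-5-hydroxy-2,3-dihydro-1-benzofuran (ring C); ring A (2R,3R), ring B (2S,3S) | O(Cc9ccccc9)c1ccc([C@H]2Oc3cc(OCc9ccccc9)cc([C@@H]4c5c(Br)c(O)c(OCc9ccccc9)cc5O[C@H]4c4ccc(OCc9ccccc9)cc4)c3[C@@H]2c2cc(OCc9ccccc9)cc3c2[C@@H](c2cc(OCc9ccccc9)cc(OCc9ccccc9)c2)[C@H](c2ccc(OCc9ccccc9)cc2)O3)cc1 | intermediate
19 | ring C bromo triflate: 18 with the ring C C5 hydroxyl as its trifluoromethanesulfonate | O(Cc9ccccc9)c1ccc([C@H]2Oc3cc(OCc9ccccc9)cc([C@@H]4c5c(Br)c(OS(=O)(=O)C(F)(F)F)c(OCc9ccccc9)cc5O[C@H]4c4ccc(OCc9ccccc9)cc4)c3[C@@H]2c2cc(OCc9ccccc9)cc3c2[C@@H](c2cc(OCc9ccccc9)cc(OCc9ccccc9)c2)[C@H](c2ccc(OCc9ccccc9)cc2)O3)cc1 | intermediate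
20 | tetramer stilbene triflate: 19 with Br at C4 of ring C replaced by (E)-2-[3,4-bis(benzyloxy)phenyl]ethenyl | O(Cc9ccccc9)c1ccc([C@H]2Oc3cc(OCc9ccccc9)cc([C@@H]4c5c(/C=C/c6ccc(OCc9ccccc9)c(OCc9ccccc9)c6)c(OS(=O)(=O)C(F)(F)F)c(OCc9ccccc9)cc5O[C@H]4c4ccc(OCc9ccccc9)cc4)c3[C@@H]2c2cc(OCc9ccccc9)cc3c2[C@@H](c2cc(OCc9ccccc9)cc(OCc9ccccc9)c2)[C@H](c2ccc(OCc9ccccc9)cc2)O3)cc1 | intermediate
21 | decabenzyl ether of the target: 20 with OTf replaced by H; ring A (2R,3R), ring B (2S,3S), ring C (2R,3R), (E)-alkene | O(Cc9ccccc9)c1ccc([C@H]2Oc3cc(OCc9ccccc9)cc([C@@H]4c5c(/C=C/c6ccc(OCc9ccccc9)c(OCc9ccccc9)c6)cc(OCc9ccccc9)cc5O[C@H]4c4ccc(OCc9ccccc9)cc4)c3[C@@H]2c2cc(OCc9ccccc9)cc3c2[C@@H](c2cc(OCc9ccccc9)cc(OCc9ccccc9)c2)[C@H](c2ccc(OCc9ccccc9)cc2)O3)cc1 | intermediate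
22 | target CNP0099535.1: ring A (2R,3R), ring B (2S,3S), ring C (2R,3R), (E)-3,4-dihydroxystyryl on C4 of ring C, ten free phenols | Oc1ccc([C@H]2Oc3cc(O)cc([C@@H]4c5c(/C=C/c6ccc(O)c(O)c6)cc(O)cc5O[C@H]4c4ccc(O)cc4)c3[C@@H]2c2cc(O)cc3c2[C@@H](c2cc(O)cc(O)c2)[C@H](c2ccc(O)cc2)O3)cc1 | target

**Step count and risks**

Total: 18 steps. Longest linear sequence: 15 steps (steps 2, 3 and 6–18, from 2-(benzyloxy)phenol through quinone 5).

Steps most likely to fail:

Step 14. The hindered alkene carbon of 17 may be outrun by benzo-ring carbons attacking the activated quinone, and the benzylic cation may be captured by an electron-rich benzo-ring carbon in a seven-membered closure before the quinone oxygen closes ring C. The quinone may also add to both alkene faces. The fallback changes the nucleophile from a benzyl-ether stilbene under Lewis-acid activation to a free 4-hydroxystilbene that reacts as a vinylogous enol through a neutral para-quinone methide under hydrogen-bond catalysis. It sets out from 15. Heck coupling of 15 with 4-acetoxystyrene (CC(=O)Oc1ccc(C=C)cc1, conditions of step 12) should give the acetoxystilbene triflate F1. Formate reduction under the conditions of step 13 should give the acetoxystilbene F2, and K2CO3 in MeOH at 0 °C the free hydroxystilbene F3. F3 and 5 with a chiral phosphoric acid of the 3,3'-bis(2,4,6-triisopropylphenyl)-BINOL type (10 mol %, the matched enantiomer to be found by trial) in toluene at −20 °C should give the ring C diol F4, with the catalyst adding its own facial control. Deprotonation of both phenols (NaH, 2.2 equiv, DMF, 0 °C) and one equivalent of benzyl bromide should alkylate the unhindered, more basic 4-phenoxide and not the C5 phenoxide flanked by Br and OBn. The fallback comes back to the route at 18.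

Step 6. The TADDOL-bound Lewis acid TiCl2(OiPr)2 may discriminate the faces of a 1,2-diaryl alkene poorly, so that 10 forms with low enantiomeric purity. The fallback replaces asymmetric induction by resolution. It sets out from 10 of low enantiomeric purity: acylation with (1S)-camphanic chloride (ClC(=O)[C@@]12CC[C@@](C)(C(=O)O1)C2(C)C; pyridine, DMAP cat., CH2Cl2) should give the (1S)-camphanate of 10 F5 and the (1S)-camphanate of the enantiomer of 10 F6. These are diastereomers and are to be separated by crystallisation or chromatography. Methanolysis of F5 (K2CO3, MeOH, 0 °C) comes back to the route at 10.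

Step 16. Insertion of the styrene into the doubly ortho-substituted aryl–palladium bond may be slow, or palladium may insert into the C–OTf bond instead. The same applies to steps 8 and 12. The fallback brings the alkene in as a preformed (E)-alkenylboron reagent, so that the C–C bond forms by transmetalation and reductive elimination. It sets out from 19 and 9. Cross-metathesis of 9 with vinylboronic acid pinacol ester (C=CB1OC(C)(C)C(C)(C)O1) using the second-generation Grubbs catalyst (H2IMes)(PCy3)Cl2Ru=CHPh in CH2Cl2 at 40 °C should give the (E)-styrylboronate F7. Suzuki–Miyaura coupling of 19 with F7 (Pd2(dba)3, [HP(t-Bu)3]BF4, K3PO4, THF/H2O, 40 °C) comes back to the route at 20.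

**Further compounds**

F1 | step 14 | acetoxystilbene triflate: 16 with 4-acetoxyphenyl in place of 4-(benzyloxy)phenyl on the styryl group | O(Cc9ccccc9)c1ccc([C@H]2Oc3cc(OCc9ccccc9)c(OS(=O)(=O)C(F)(F)F)c(/C=C/c4ccc(OC(C)=O)cc4)c3[C@@H]2c2cc(OCc9ccccc9)cc3c2[C@@H](c2cc(OCc9ccccc9)cc(OCc9ccccc9)c2)[C@H](c2ccc(OCc9ccccc9)cc2)O3)cc1
F2 | step 14 | acetoxystilbene: F1 with OTf replaced by H | O(Cc9ccccc9)c1ccc([C@H]2Oc3cc(OCc9ccccc9)cc(/C=C/c4ccc(OC(C)=O)cc4)c3[C@@H]2c2cc(OCc9ccccc9)cc3c2[C@@H](c2cc(OCc9ccccc9)cc(OCc9ccccc9)c2)[C@H](c2ccc(OCc9ccccc9)cc2)O3)cc1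
F3 | step 14 | free hydroxystilbene: 17 with OH in place of the benzyloxy group on the styryl ring | O(Cc9ccccc9)c1ccc([C@H]2Oc3cc(OCc9ccccc9)cc(/C=C/c4ccc(O)cc4)c3[C@@H]2c2cc(OCc9ccccc9)cc3c2[C@@H](c2cc(OCc9ccccc9)cc(OCc9ccccc9)c2)[C@H](c2ccc(OCc9ccccc9)cc2)O3)cc1
F4 | step 14 | ring C diol: 18 with a free hydroxyl on the 4-hydroxyphenyl group at C2 of ring C | O(Cc9ccccc9)c1ccc([C@H]2Oc3cc(OCc9ccccc9)cc([C@@H]4c5c(Br)c(O)c(OCc9ccccc9)cc5O[C@H]4c4ccc(O)cc4)c3[C@@H]2c2cc(OCc9ccccc9)cc3c2[C@@H](c2cc(OCc9ccccc9)cc(OCc9ccccc9)c2)[C@H](c2ccc(OCc9ccccc9)cc2)O3)cc1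
F5 | step 6 | (1S)-camphanate of 10 (ester at the C5 oxygen), (2R,3R) | Brc1c(OC(=O)[C@@]34CC[C@@](C)(C(=O)O3)C4(C)C)c(OCc9ccccc9)cc2c1[C@@H](c1cc(OCc9ccccc9)cc(OCc9ccccc9)c1)[C@H](c1ccc(OCc9ccccc9)cc1)O2
F6 | step 6 | (1S)-camphanate of the enantiomer of 10, (2S,3S) | Brc1c(OC(=O)[C@@]34CC[C@@](C)(C(=O)O3)C4(C)C)c(OCc9ccccc9)cc2c1[C@H](c1cc(OCc9ccccc9)cc(OCc9ccccc9)c1)[C@@H](c1ccc(OCc9ccccc9)cc1)O2
F7 | step 16 | (E)-2-[3,4-bis(benzyloxy)phenyl]ethenylboronic acid pinacol ester | CC1(C)OB(/C=C/c2ccc(OCc9ccccc9)c(OCc9ccccc9)c2)OC1(C)C
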